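Two questions, and the harder one goes first.

| flask | Xa | Xb | Xc | time |
|---|---|---|---|---|
| south | 1.00 M | 1.10 M | 0.00200 M |  |
| south-east | 0.600 M | 0.700 M | 0.00200 M |  |
| north-west | 1.00 M | 1.10 M | 0.00600 M |  |
| east | 0.500 M | 0.550 M | 0.00200 M | 7.0 min |

| run | time / min | [Xp] / M |
|---|---|---|
| south run | 0.28 | 0.061 |
| south run | 0.48 | 0.089 |
| south run | 0.82 | 0.139 |
| south run | 1.4 | 0.201 |
| south run | 2.4 | 0.268 |
| south run | 4.1 | 0.318 |
| south run | 7.0 | 0.346 |
| south-east run | 0.28 | 0.025 |
| south-east run | 0.48 | 0.048 |
| south-east run | 0.82 | 0.067 |
| south-east run | 1.4 | 0.093 |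
| south-east run | 2.4 | 0.123 |
| south-east run | 4.1 | 0.149 |
| south-east run | 7.0 | 0.167 |
| north-west run | 0.28 | 0.158 |
| north-west run | 0.48 | 0.242 |
| north-west run | 0.82 | 0.346 |
| north-west run | 1.4 | 0.440 |
| north-west run | 2.4 | 0.532 |
| north-west run | 4.1 | 0.574 |
| north-west run | 7.0 | 0.595 |

(readings scatter by 0.003 M)

- Overall: Xa + Xb -> Xp, with Xc as catalyst.
- Constant volume, constant temperature.
- Bound and free are read together.
- An order is taken over about fifteen percent of the charge, up and down.

- the power of [Xc] that the first rate follows, about the charge of the south run; measure it at two percent of Xa made into Xp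
- Xp in the east run at 7.0 min, as a share of the Xa charged

"Which runs speak for the east flask?" The south and south-east runs, since their Xc equals its 0.00200 M.

"What do you compare?" The share of the Xa charged that has become Xp at 7.0 min: 34.6% in the south run against 27.8% in the south-east run. The share exponent, a kind of apparent order, is the power of the Xb charge that this share follows at a fixed time and equal Xc. These two readings make it 0.481.

"But Xa moved as well. Why credit Xb?" These two runs change Xa and Xb together. Still, Xb over Xa is 1.10 in the east flask, 1.10 in the south run and 1.17 in the south-east run, so the three charges lie nearly on one line, and the exponent is used along that line. Scaling the south-east share to the east charge of Xb, I get 24.8%.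

"And the catalyst?" The first readings, north-west over south, give a power of 0.866. That chord spans 0.158 M of Xp in the north-west run against 0.061 M in the south run, so it bends more there, and the power at two percent should stand higher. I commit to about 1.

The forecast, which opens from “The runs stall well short of full conversion”, gives 1.06 for the power and 23.8% for the east share, which is lower than my figure by 1.00 percentage point.

The east flask gives 24.0%, and the power of Xc is 1.0. These steps ran in the flasks:

    Xc + Xb ⇌ Xc.Xb, settled at all times (0.5950 M⁻¹)
    Xc.Xb + Xa → Xp + Xc (291.0 M⁻¹ min⁻¹)
    Xa → Z (0.3024 min⁻¹)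
    Xb → G (0.1314 min⁻¹)

Early in the south run the apparent order in Xb is 0.65, higher than the share exponent of 0.481 read at 7.0 min. Taken from the south run to the east flask, the same exponent reads 0.525. Applied to the south run's share of 31.8% at 4.1 min, it gives 25.6% for the south-east run, about a quarter. That run's own reading at 4.1 min is 0.149 M of Xp, which is 24.8% of its Xa.

The readings are calculated from invented constants.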